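## Structural features

The target 25 consists of two six-membered carbocycles joined by a single CH2 group. Ring A is a fully substituted acylphloroglucinol (butyryl at C6, free hydroxyls at C5 and C7) whose third oxygen is part of a fused 2,2-dimethyl-2H-pyran (O1, C2, C3=C4). Ring B is a dearomatised, doubly enolised 2-acetylcyclohexane-1,3,5-trione. The bridge runs from C8 of the chromene to C6 of ring B, so each of its two bonds ends at the most nucleophilic carbon of a vinylogous acid.

The only stereocentre is the all-carbon quaternary C4 of ring B. It carries a methyl group and an E-geranyl chain and lies between the enol carbons C3 and C5. It has no stereogenic neighbour, so nothing in the molecule can relay or correct its configuration. C4 is stereogenic only because the two halves of ring B differ at a distance (acetyl on C2, bridge on C6). Any exchange of the C3 and C5 arms, or loss and return of the acetyl group, therefore amounts to racemisation, although C4 itself cannot epimerise.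

The fragile parts are:
- the geranyl 1,5-diene and the chromene C3=C4 olefin, which are acid-sensitive because the enol oxygens beside the geranyl chain cyclise on protonation;
- the electron-rich phenol and enol units, which are sensitive to oxidants;
- the bridge, which strong base can open by retro-Michael cleavage and scramble to symmetrical dimers.

The real difficulty is the absolute configuration at C4. Methyl and C1'H2 differ only beyond their first atom, and C3 and C5 are almost alike.

The key step exploits the following feature. C3, C4 and C5, together with the methyl group and C1', form the carbon skeleton of 2,2-dimethylmalonic acid in which one hydrogen of one methyl group is replaced by the alkenyl carbon C2'. Forming C1'–C2' on a malonamate whose two carbonyl arms already differ creates the stereocentre and completes the geranyl chain in one operation.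

## Logic of the disconnections

**25 to 16 and 23 (through 24).** The bond between the bridge CH2 and C6 of ring B is cut. This splits the molecule into two halves of similar size, and the enantioenriched half enters only in the last step. The forward step must be cross-selective. The bridge carbon is therefore placed on ring A beforehand as a latent electrophile, so that ring A can only accept and ring B can only donate. Conditions must stay near neutral so that the bridge is not reopened.

**23 to 22.** The C8–CH2 bond is cut. C8 is the only free ring carbon, so no regiochemical question arises. The forward step has to stop at the aminomethyl stage and must not proceed to a symmetrical dimer.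

**22 to 19 and 20 (through 21).** The C4a–C4 and O1–C2 bonds are cut, which removes the pyran ring in one move and leaves a simple acylphloroglucinol and a C5 enal. The forward step must close through the oxygen para to the acyl group and must annulate only once.

**19 to 17 and 18.** The aryl–acyl bond is cut. The threefold symmetry of 17 makes the site of acylation irrelevant, and the forward step only has to stop after one acylation.

**16 to 15.** The C2–C3 bond is cut, which opens ring B to an acyclic triketo ester with unchanged oxidation levels. The forward closure has to be C-acylation at the carbon between the two ketones rather than O-acylation, so it must run under equilibrating basic conditions.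

**15 to 12 and 13 (as 14).** The C5–C6 bond is cut, which separates an achiral five-carbon unit from the chiral malonyl unit. The forward step has one strict demand: the carbon nucleophile must attack only the activated amide arm. That arm becomes C5 and the ester arm becomes C3, and with this mapping (R)-11 leads to (R)-C4. First attack at the ester arm would lead to the mirror-image ring B.

**12 to 11.** The N–carbamate bond is cut. The group that directs the C–H step is re-used as the leaving group after one activation, so no change of functional group is needed between the key step and ring construction.

**11 to 5 and 10.** The C1'–C2' bond is cut. This removes nine carbons, the olefin geometry problem and the stereocentre at once, and leaves an achiral gem-dimethyl malonamate. The forward step must distinguish two enantiotopic methyl groups, keep the olefin geometry and stop after one alkenylation.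

**5 to 2 and 3 (through 4), and 2 to 1.** The amide C–N bond and one ester C–O bond are cut. The only demand is clean mono-differentiation of a symmetrical diester.

**10 to 8 (through 9), and 8 to 6 (through 7).** The C–I and C–CH3 bonds at the trisubstituted olefin are cut back to a terminal alkyne, and the alkyne is traced to a methyl ketone. The forward step must add methyl and metal syn and regioselectively, because this fixes the E geometry of C2'=C3' in 25.

## Other disconnections considered

**Alternative 1:** The cut goes through C5–C6 and C2–C3. It divides ring B into 13 and an enantiopure 2-geranyl-2-methylmalonic half-ester activated as its acyl imidazole A1.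
- Forward key step: 14 is acylated at its terminal carbon by the imidazolide carbonyl of A1. The central carbon of the resulting triketo ester then condenses with the methyl ester and gives the ring B unit A2, which is the same compound as 16.
- In favour: both ring bonds come from a cheap diketone, all oxidation levels are correct, and A1 has only one highly reactive carbonyl, with no carbamate carbonyl and no fluoroarene.
- Against: the step creates no stereocentre. It presupposes enantiopure A1, whose origin (esterase desymmetrisation, resolution or auxiliary-controlled alkylation) must be added. For a lipophilic C10 chain the sense and level of an enzymatic desymmetrisation are hard to foresee.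
- Comparison: in structure and mechanism this is the ring construction of steps 7 and 8, so the two plans are equal on ring formation. A1 is the better acyl donor than 12. If A1 comes from malonate geranylation, enzymatic hydrolysis and activation, the alternative is also shorter and rests wholly on established reactions, so it is better on risk and step count. The chosen plan answers what this alternative leaves open. It sets C4, differentiates the arms and builds the chain in one catalytic event, and either antipode is available by choice of ligand.

**Alternative 2:** The cut is C4–C3. The quaternary carbon is traced to the tertiary epoxide carbon of the epoxy silyl ether A4, made from the allylic alcohol A3 by Sharpless epoxidation and silylation.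
- Forward key step: methylaluminium bis(4-bromo-2,6-di-tert-butylphenoxide) ionises the epoxide at its tertiary carbon. The silyloxymethyl group migrates anti to the leaving oxygen and gives the aldehyde A5.
- In favour: the configuration comes from an epoxidation whose sense is predictable and which picks the allylic alcohol olefin out of three. The 1,2-shift is stereospecific. The two arms (CHO as future C5, CH2OSi as future C3) are clearly different.
- Against: A3 is a skipped triene with two defined trisubstituted olefins and has to be built first. The developing cation in A4 is homoallylic to C2'=C3', so olefin participation or hydride shift can compete with the desired migration. Both arms are under-oxidised, so deprotection, three oxidation-level changes and an esterification in the presence of three olefins are needed to reach A1.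
- Comparison: this alternative is better on predictability of the absolute configuration. On mechanism, both plans are catalyst-controlled, here with an additional stereospecific transfer. On step economy the chosen plan is clearly ahead, because 11 already has both carbonyl carbons at the acid level and is three steps from 16.

**Alternative 3:** The cut is the C4–CH3 bond, which leads back to the γ-phosphoryloxy enoate A6.
- Forward key step: dimethylzinc and a monovalent copper salt with a chiral peptide-type or carbene ligand deliver methyl to the geranyl-bearing α-carbon with allylic loss of phosphate. This gives the vinyl ester A7.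
- In favour: copper-catalysed allylic substitution of such enoates is an established way to all-carbon quaternary α-centres. The ester arm (C3) is at the right oxidation level, and the vinyl group already contains C5 and C6.
- Against: A6 needs a geometrically pure trisubstituted enoate. Methyl is the least reactive group to transfer from zinc. The vinyl group must be converted by Wacker oxidation beside a quaternary carbon into the methyl ketone A8. A8 then has to be acetoacetylated at its methyl group to reach 15, a C-acylation that is prone to O-acylation and lacks a simple reagent. Plain acetylation followed by ring closure would pass through a symmetrical trione and erase the stereocentre.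
- Comparison: on the precedent of the stereo-defining step this alternative is better than the chosen plan. On structure it is about equal up to the quaternary carbon. On step economy and on the link to ring B it is weaker, because the chosen plan reaches 15 from its key product in two steps by a standard dianion acylation.

Key step: step 5

Assumption: the ligand antipode that leads to (R)-11 cannot be derived from first principles for a malonamate. Both antipodes of the ligand are accessible, the one that gives (R)-11 is used, and the configuration of 11 is to be secured by correlation.

Assumption: ring B compounds are drawn in the enol tautomer of the target structure, and the descriptor R at C4 refers to that tautomer.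

## Steps

Step 1
Reactants: 1 dimethyl 2,2-dimethylmalonate
Product: 2 3-methoxy-2,2-dimethyl-3-oxopropanoic acid (monomethyl 2,2-dimethylmalonate)
Conditions: KOH (1.0 equiv), MeOH, rt; then dilute aq. HCl, 0 °C
Reagents that add atoms: potassium hydroxide, [K+].[OH-]
Why: Mono-saponification of a symmetrical diester: only one equivalent of hydroxide is used, and the carboxylate formed first shields the remaining hindered ester, so the reaction should stop at the half-ester. 2 has no α-hydrogen and is stable to decarboxylation at room temperature.

Step 2
Reactants: 2 3-methoxy-2,2-dimethyl-3-oxopropanoic acid; 3 2,3,5,6-tetrafluoro-4-(trifluoromethyl)aniline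
Product: 5 methyl 2,2-dimethyl-3-oxo-3-{[2,3,5,6-tetrafluoro-4-(trifluoromethyl)phenyl]amino}propanoate, via acid chloride 4 (not isolated)
Conditions: (COCl)2 (1.2 equiv), DMF (cat.), CH2Cl2, 0 °C to rt; evaporate; then 3, toluene, 110 °C
Reagents that add atoms: oxalyl chloride, ClC(=O)C(=O)Cl (chlorine of 4 only; nothing of it remains in 5)
Why: Acid chloride formation followed by N-acylation; the polyfluoroaniline is a very weak nucleophile and needs the acid chloride and heat, which 4 tolerates because it has no α-hydrogen (no ketene) and no acid-sensitive group. The electron-poor aryl group makes the N–H acidic enough to bind palladium as an amidate in step 5.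

Step 3
Reactants: 6 6-methylhept-5-en-2-one
Product: 8 6-methylhept-5-en-1-yne, via enol phosphate 7 (not isolated)
Conditions: LDA (LiN(iPr)2, 1.1 equiv), THF, −78 °C; ClP(O)(OEt)2, −78 °C to rt; then LDA (2.3 equiv), THF, −78 °C to rt; aq. NH4Cl
Reagents that add atoms: diethyl chlorophosphate, CCOP(=O)(Cl)OCC (phosphate group of 7 only; nothing of it remains in 8)
Why: Conversion of a methyl ketone into a terminal alkyne through its enol phosphate: kinetic deprotonation at the methyl group, O-phosphorylation, then base-induced elimination of diethyl phosphate. The last equivalent of base stores the product as its acetylide, which prevents isomerisation to an allene or internal alkyne, and the trisubstituted olefin is inert.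

Step 4
Reactants: 8 6-methylhept-5-en-1-yne
Product: 10 (E)-1-iodo-2,6-dimethylhepta-1,5-diene, via alkenylalane 9 (not isolated)
Conditions: Me3Al (2.0 equiv), Cp2ZrCl2 (0.2 equiv), CH2Cl2, 0 °C to rt; then I2, THF, −30 to 0 °C
Reagents that add atoms: trimethylaluminium, C[Al](C)C (methyl group at C2 of 10 and the dimethylaluminium group of 9); iodine, [I][I]
Why: Negishi zirconium-catalysed methylalumination adds methyl and aluminium syn across the alkyne with aluminium at the terminal carbon, and iodinolysis of the C–Al bond proceeds with retention, so the E geometry of the later C2'=C3' olefin is fixed here. The isolated trisubstituted olefin does not carboaluminate.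

Step 5
Reactants: 5 methyl 2,2-dimethyl-3-oxo-3-{[2,3,5,6-tetrafluoro-4-(trifluoromethyl)phenyl]amino}propanoate; 10 (E)-1-iodo-2,6-dimethylhepta-1,5-diene
Product: 11 methyl (2R,4E)-2,5,9-trimethyl-2-{[2,3,5,6-tetrafluoro-4-(trifluoromethyl)phenyl]carbamoyl}deca-4,8-dienoate (the (R)-2-geranyl-2-methylmalonamate)
Conditions: 5 (1.5 equiv), 10 (1.0 equiv), Pd(OAc)2 (10 mol %), chiral N-acetyl aminomethyl-oxazoline ligand (15 mol %; for example N-[1-(4-benzyl-4,5-dihydrooxazol-2-yl)-2,2-dimethylpropyl]acetamide, antipode as assumed above), Ag2CO3 (1.0 equiv), (CF3)2CHOH, 70 °C, N2, dark
Reagents that add atoms: none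
Why: Proposed new method: the acidic N–H of 5 is deprotonated and binds divalent palladium as an amidate, the chiral ligand takes two further sites, and its acetamide group acts as internal base in a concerted metalation–deprotonation of one methyl group, giving a five-membered palladacycle (Pd, N, amide carbon, C4, CH2). Oxidative addition of 10 gives a tetravalent alkyl(alkenyl)palladium species, reductive elimination forms C1'–C2' with retention of the E geometry, and Ag2CO3 removes both iodide and the proton so that no free acid builds up beside the 1,5-diene. The closest known reaction type is the ligand-controlled enantioselective β-C(sp3)–H arylation, alkenylation and alkynylation of isopropyl or gem-dimethyl groups in electron-poor N-aryl carboxamides; the new elements are the α-ester of a malonamate and an unactivated trisubstituted alkenyl iodide. No ring is closed. The one new stereocentre, C4, is controlled solely by the ligand, which decides in the C–H cleavage transition state which enantiotopic methyl group is metalated, since the substrate has no bias of its own. Site selectivity follows from ring size (only the two C-methyl groups can give a five-membered palladacycle), the fluorinated alcohol hydrogen-bonds to the ester and weakens its competing coordination, and the oxazoline ligand class is preferred to the quinoline class because the latter is the one that opens methylene C–H bonds, which in 11 would be the allylic C1'–H. Monoalkenylation rests on excess 5, limiting 10 and the greater crowding of 11; a second alkenylation should consume mainly the minor enantiomer, whose remaining methyl group is the one the catalyst prefers, and so should raise rather than lower the enantiomeric purity of 11.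

Step 6
Reactants: 11 methyl (2R,4E)-2,5,9-trimethyl-2-{[2,3,5,6-tetrafluoro-4-(trifluoromethyl)phenyl]carbamoyl}deca-4,8-dienoate
Product: 12 methyl (2R,4E)-2-{(tert-butoxycarbonyl)[2,3,5,6-tetrafluoro-4-(trifluoromethyl)phenyl]carbamoyl}-2,5,9-trimethyldeca-4,8-dienoate (N-Boc imide)
Conditions: Boc2O (3 equiv), DMAP (0.5 equiv), MeCN, rt to 40 °C
Reagents that add atoms: di-tert-butyl dicarbonate, CC(C)(C)OC(=O)OC(=O)OC(C)(C)C
Why: DMAP-catalysed N-tert-butoxycarbonylation of a secondary anilide. The resulting N-acyl carbamate is twisted and has lost its amide resonance, which turns the directing group into a leaving group; ester, olefins and C4 are untouched.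

Step 7
Reactants: 12 N-Boc imide; 13 pentane-2,4-dione
Product: 15 methyl (2R)-2-[(2E)-3,7-dimethylocta-2,6-dien-1-yl]-2-methyl-3,5,7-trioxooctanoate, via dilithio dianion 14 (not isolated)
Conditions: 13 (2.5 equiv), LDA (LiN(iPr)2, 5.0 equiv), THF, 0 °C; then 12 (1.0 equiv), −78 to −30 °C; aq. NH4Cl
Reagents that add atoms: lithium diisopropylamide, [Li+].CC(C)[N-]C(C)C (lithium of 14 only; nothing of it remains in 15)
Why: γ-Acylation of a 1,3-diketone dianion (Claisen-type C-acylation): 14 reacts at its more basic terminal carbon, and the excess of 14 deprotonates the more acidic product so that it is not attacked again. The imide carbonyl is far more electrophilic than the equally hindered methyl ester, so C5–C6 forms at the former amide arm, which carries (R)-11 over to the (R)-configured ring B.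

Step 8
Reactants: 15 methyl (2R)-2-[(2E)-3,7-dimethylocta-2,6-dien-1-yl]-2-methyl-3,5,7-trioxooctanoate
Product: 16 (R)-2-acetyl-4-[(2E)-3,7-dimethylocta-2,6-dien-1-yl]-3,5-dihydroxy-4-methylcyclohexa-2,5-dien-1-one (ring B unit)
Conditions: NaOMe (3 equiv), MeOH, 0 to 50 °C; then cold dilute aq. HCl to pH 3, immediate extraction
Reagents that add atoms: none
Why: Dieckmann-type intramolecular Claisen condensation, a 6-exo-trig attack of C2 (the carbon between the two ketones of the former 13) on the ester carbonyl C3. An enol lactone formed by O-acylation is reopened by methoxide whereas 16 is withdrawn as its very stable enolate, so the C-acylated ring is the thermodynamic sink. Methoxide matches the ester, and the quaternary C4 is not affected.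

Step 9
Reactants: 17 phloroglucinol; 18 butanoyl chloride
Product: 19 1-(2,4,6-trihydroxyphenyl)butan-1-one
Conditions: AlCl3 (4 equiv), CH2Cl2–PhNO2, 40 °C; then ice and dilute aq. HCl
Reagents that add atoms: none
Why: Friedel–Crafts acylation; the three equivalent ring positions remove any regiochemical question, and the first acyl group deactivates the ring toward a second acylation.

Step 10
Reactants: 19 1-(2,4,6-trihydroxyphenyl)butan-1-one; 20 3-methylbut-2-enal
Product: 22 1-(5,7-dihydroxy-2,2-dimethyl-2H-chromen-6-yl)butan-1-one, via dienone 21 (not isolated)
Conditions: 20 (1.0 equiv), ethylenediammonium diacetate (20 mol %), MeOH, 65 °C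
Reagents that add atoms: none
Why: Knoevenagel-type condensation of the iminium ion of 20 at a free ring carbon, loss of water to dienone 21 and oxa-6π electrocyclisation (formal [3+3] chromene annulation). Closure through the oxygen para to the acyl group gives 22 and keeps both hydroxyls beside the ketone; closure through an ortho oxygen gives the 8-butanoyl isomer, which is expected as a by-product and has to be separated, and limiting 20 suppresses a second annulation.

Step 11
Reactants: 22 1-(5,7-dihydroxy-2,2-dimethyl-2H-chromen-6-yl)butan-1-one
Product: 23 1-{8-[(dimethylamino)methyl]-5,7-dihydroxy-2,2-dimethyl-2H-chromen-6-yl}butan-1-one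
Conditions: aq. CH2O (37 %, 1.1 equiv), aq. Me2NH (40 %, 1.3 equiv), EtOH, 0 °C to rt
Reagents that add atoms: formaldehyde, C=O; dimethylamine, CNC
Why: Phenol Mannich reaction; C8 is the only unsubstituted and by far the most nucleophilic carbon of 22, so the site of aminomethylation is unambiguous. Excess amine and low temperature keep the product at the Mannich base stage.

Step 12
Reactants: 16 ring B unit; 23 1-{8-[(dimethylamino)methyl]-5,7-dihydroxy-2,2-dimethyl-2H-chromen-6-yl}butan-1-one
Product: 25 (R)-2-acetyl-6-[(6-butanoyl-5,7-dihydroxy-2,2-dimethyl-2H-chromen-8-yl)methyl]-4-[(2E)-3,7-dimethylocta-2,6-dien-1-yl]-3,5-dihydroxy-4-methylcyclohexa-2,5-dien-1-one (target), via quinone methide 24 (not isolated)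
Conditions: 16 (1.0 equiv), 23 (1.05 equiv), 1,4-dioxane, 90 °C, slow N2 stream
Reagents that add atoms: none
Why: Alkylation of a cyclic β-triketone with a phenolic Mannich base: the acidic enol 16 protonates the amine of 23, dimethylamine is lost to give quinone methide 24, and C6 of 16, its only free nucleophilic carbon, adds in Michael fashion with rearomatisation of ring A. Only ring A can become the electrophile and only ring B the nucleophile, which excludes the symmetrical dimers of a free formaldehyde condensation. No strong acid or base is present, a secondary amine cannot form a stable enaminone with the acetyl group, and C4 is not touched.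

## Compound list

1 | dimethyl 2,2-dimethylmalonate | COC(=O)C(C)(C)C(=O)OC | starting material
2 | 3-methoxy-2,2-dimethyl-3-oxopropanoic acid | COC(=O)C(C)(C)C(=O)O | intermediate
3 | 2,3,5,6-tetrafluoro-4-(trifluoromethyl)aniline | Nc1c(F)c(F)c(C(F)(F)F)c(F)c1F | starting material
4 | methyl 3-chloro-2,2-dimethyl-3-oxopropanoate | COC(=O)C(C)(C)C(=O)Cl | intermediate
5 | methyl 2,2-dimethyl-3-oxo-3-{[2,3,5,6-tetrafluoro-4-(trifluoromethyl)phenyl]amino}propanoate | COC(=O)C(C)(C)C(=O)Nc1c(F)c(F)c(C(F)(F)F)c(F)c1F | intermediate
6 | 6-methylhept-5-en-2-one | CC(C)=CCCC(C)=O | starting material
7 | diethyl 6-methylhepta-1,5-dien-2-yl phosphate | C=C(CCC=C(C)C)OP(=O)(OCC)OCC | intermediate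
8 | 6-methylhept-5-en-1-yne | C#CCCC=C(C)C | intermediate
9 | [(E)-2,6-dimethylhepta-1,5-dien-1-yl]dimethylaluminium | C[Al](C)/C=C(\C)CCC=C(C)C | intermediate
10 | (E)-1-iodo-2,6-dimethylhepta-1,5-diene | I/C=C(\C)CCC=C(C)C | intermediate
11 | methyl (2R,4E)-2,5,9-trimethyl-2-{[2,3,5,6-tetrafluoro-4-(trifluoromethyl)phenyl]carbamoyl}deca-4,8-dienoate | FC(F)(F)c1c(F)c(F)c(NC(=O)[C@@](C)(C/C=C(\C)CCC=C(C)C)C(=O)OC)c(F)c1F | intermediate
12 | methyl (2R,4E)-2-{(tert-butoxycarbonyl)[2,3,5,6-tetrafluoro-4-(trifluoromethyl)phenyl]carbamoyl}-2,5,9-trimethyldeca-4,8-dienoate | FC(F)(F)c1c(F)c(F)c(N(C(=O)OC(C)(C)C)C(=O)[C@@](C)(C/C=C(\C)CCC=C(C)C)C(=O)OC)c(F)c1F | intermediate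
13 | pentane-2,4-dione | CC(=O)CC(C)=O | starting material
14 | dilithium 1,3-dianion of pentane-2,4-dione | [Li+].[Li+].[CH2-]C(=O)[CH-]C(C)=O | intermediate
15 | methyl (2R)-2-[(2E)-3,7-dimethylocta-2,6-dien-1-yl]-2-methyl-3,5,7-trioxooctanoate | CC(=O)CC(=O)CC(=O)[C@@](C)(C/C=C(\C)CCC=C(C)C)C(=O)OC | intermediate
16 | (R)-2-acetyl-4-[(2E)-3,7-dimethylocta-2,6-dien-1-yl]-3,5-dihydroxy-4-methylcyclohexa-2,5-dien-1-one | C1=C(O)[C@@](C)(C/C=C(\C)CCC=C(C)C)C(O)=C(C(C)=O)C1=O | intermediate
17 | phloroglucinol | Oc1cc(O)cc(O)c1 | starting material
18 | butanoyl chloride | CCCC(=O)Cl | starting material
19 | 1-(2,4,6-trihydroxyphenyl)butan-1-one | CCCC(=O)c1c(O)cc(O)cc1O | intermediate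
20 | 3-methylbut-2-enal | CC(C)=CC=O | starting material
21 | 4-butanoyl-3,5-dihydroxy-2-(3-methylbut-2-en-1-ylidene)cyclohexa-3,5-dien-1-one (side chain cis to the ring ketone) | CCCC(=O)C1=C(O)/C(=C/C=C(C)C)C(=O)C=C1O | intermediate
22 | 1-(5,7-dihydroxy-2,2-dimethyl-2H-chromen-6-yl)butan-1-one | CCCC(=O)c1c(O)c2c(cc1O)OC(C)(C)C=C2 | intermediate
23 | 1-{8-[(dimethylamino)methyl]-5,7-dihydroxy-2,2-dimethyl-2H-chromen-6-yl}butan-1-one | CCCC(=O)c1c(O)c2c(c(CN(C)C)c1O)OC(C)(C)C=C2 | intermediate
24 | 6-butanoyl-5-hydroxy-2,2-dimethyl-8-methylidene-2H-chromen-7(8H)-one | CCCC(=O)C1=C(O)C2=C(OC(C)(C)C=C2)C(=C)C1=O | intermediate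
25 | (R)-2-acetyl-6-[(6-butanoyl-5,7-dihydroxy-2,2-dimethyl-2H-chromen-8-yl)methyl]-4-[(2E)-3,7-dimethylocta-2,6-dien-1-yl]-3,5-dihydroxy-4-methylcyclohexa-2,5-dien-1-one | CCCC(=O)c1c(O)c2c(c(CC3=C(O)[C@@](C)(C/C=C(\C)CCC=C(C)C)C(O)=C(C(C)=O)C3=O)c1O)OC(C)(C)C=C2 | target

## Step count and least certain steps

Total step count: 12 steps.

Longest linear sequence: 7 steps (steps 1, 2, 5, 6, 7, 8 and 12). The branch through steps 3 and 4 is equally long. The ring A branch (steps 9 to 11) is shorter and joins in step 12.

**Step 5 (key step, beyond known chemistry).**
- The most likely failure is slow oxidative addition of the hindered, electronically unactivated alkenyl iodide to the palladacycle. The catalyst would then decay to metal while silver-mediated homocoupling or protodeiodination uses up the iodide.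
- Methyl discrimination may also be weaker than with α-hydrogen amides, because the α-ester changes the preferred conformation in the C–H cleavage and can compete for a coordination site.
- Minor pathways are attack of the palladium-bound amide nitrogen on the new γ,δ-olefin and a second alkenylation.
- Fallback, using known chemistry (malonate alkylation and esterase desymmetrisation of a prochiral α,α-disubstituted malonate): it keeps 13 as its only numbered input, replaces 1 to 12 and comes back to the route at 15. Commercial dimethyl 2-methylmalonate is alkylated with geranyl bromide (NaH, THF) to dimethyl 2-geranyl-2-methylmalonate F1. Pig liver esterase in phosphate buffer cleaves one of the two enantiotopic esters to the (R)-half-ester F2. Its enantiomeric purity can be raised by crystallising the salt with 1-phenylethylamine. F2 is then activated and joined with 14 as described in the fallback to step 7 (imidazolide F3), which gives 15.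

**Step 7.**
- The acyl carbon of 12 is neopentyl-like, so attack of the carbanion may be diverted to the carbamate carbonyl (returning the anilide) or to a ring fluorine by nucleophilic aromatic substitution.
- Any first attack at the ester arm followed by closure on the imide would build the mirror-image ring and erode the enantiomeric purity without leaving a visible by-product.
- Fallback, which changes the acyl donor class: it sets out from 12 and comes back at 15. The small α-nucleophile hydroperoxide (LiOH, H2O2, THF–water, 0 °C, then Na2SO3) cleaves 12 to the (R)-half-ester F2. 1,1'-Carbonyldiimidazole in THF converts F2 into the imidazolide F3, which has a single activated carbonyl and no fluoroarene. Addition of F3 to 14 at −78 °C gives 15.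

**Step 12.**
- The quinone methide may be captured at an enol oxygen, may add to an olefin in a hetero-Diels–Alder manner, or may add twice to C6.
- Prolonged heating with the liberated amine may reopen the bridge by retro-Michael cleavage and redistribute the halves into symmetrical dimers.
- Fallback, which builds the bridge at the aldehyde oxidation level: it sets out from 22 and 16 and comes back at 25. Vilsmeier–Haack formylation of 22 (POCl3, DMF, EtOAc, rt, aqueous hydrolysis) gives the 8-carbaldehyde F5. Organocatalytic reductive alkylation of 16 with F5 (L-proline cat., Hantzsch ester, CH2Cl2, rt) condenses the two halves and delivers hydride in the same flask, giving 25. The bridge carbon again belongs to ring A only.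

**Step 10.**
- The electrocyclisation has little intrinsic preference between the para and the ortho oxygen, so poor regioselectivity and a laborious separation are the most likely problems. A second annulation at the remaining free carbon is the next.
- Fallback, which fixes the ring oxygen before the C–C bond is made: it sets out from 19 and comes back at 22. The non-chelated and most acidic 4-hydroxyl of 19 is alkylated with 3-chloro-3-methylbut-1-yne (DBU, CuCl2 cat., MeCN, 0 °C) to the aryl 1,1-dimethylpropargyl ether F4. Heating F4 in xylene triggers aromatic Claisen rearrangement, 1,5-hydrogen shift and oxa-6π closure. The two ortho carbons are equivalent and the oxygen is already in place, so only 22 can result.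

## Further compounds

F1 | step 5 | dimethyl 2-[(2E)-3,7-dimethylocta-2,6-dien-1-yl]-2-methylmalonate | COC(=O)C(C)(C/C=C(\C)CCC=C(C)C)C(=O)OC
F2 | step 5 | (2R,4E)-2-(methoxycarbonyl)-2,5,9-trimethyldeca-4,8-dienoic acid | OC(=O)[C@@](C)(C/C=C(\C)CCC=C(C)C)C(=O)OC
F3 | step 7 | methyl (2R,4E)-2-(1H-imidazole-1-carbonyl)-2,5,9-trimethyldeca-4,8-dienoate | O=C(n1ccnc1)[C@@](C)(C/C=C(\C)CCC=C(C)C)C(=O)OC
F4 | step 10 | 1-{2,6-dihydroxy-4-[(2-methylbut-3-yn-2-yl)oxy]phenyl}butan-1-one | CCCC(=O)c1c(O)cc(OC(C)(C)C#C)cc1O
F5 | step 12 | 6-butanoyl-5,7-dihydroxy-2,2-dimethyl-2H-chromene-8-carbaldehyde | CCCC(=O)c1c(O)c2c(c(C=O)c1O)OC(C)(C)C=C2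
A1 | alternative 1 | methyl (2R,4E)-2-(1H-imidazole-1-carbonyl)-2,5,9-trimethyldeca-4,8-dienoate | O=C(n1ccnc1)[C@@](C)(C/C=C(\C)CCC=C(C)C)C(=O)OC
A2 | alternative 1 | (R)-2-acetyl-4-[(2E)-3,7-dimethylocta-2,6-dien-1-yl]-3,5-dihydroxy-4-methylcyclohexa-2,5-dien-1-one | C1=C(O)[C@@](C)(C/C=C(\C)CCC=C(C)C)C(O)=C(C(C)=O)C1=O
A3 | alternative 2 | (2E,5E)-3,6,10-trimethylundeca-2,5,9-trien-1-ol | OC/C=C(\C)C/C=C(\C)CCC=C(C)C
A4 | alternative 2 | tert-butyl({(2S,3S)-3-[(2E)-3,7-dimethylocta-2,6-dien-1-yl]-3-methyloxiran-2-yl}methoxy)dimethylsilane | CC(C)(C)[Si](C)(C)OC[C@@H]1O[C@@]1(C)C/C=C(\C)CCC=C(C)C
A5 | alternative 2 | (2S,4E)-2-{[(tert-butyldimethylsilyl)oxy]methyl}-2,5,9-trimethyldeca-4,8-dienal | O=C[C@@](C)(C/C=C(\C)CCC=C(C)C)CO[Si](C)(C)C(C)(C)C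
A6 | alternative 3 | methyl (2E)-4-[(diethoxyphosphoryl)oxy]-2-[(2E)-3,7-dimethylocta-2,6-dien-1-yl]but-2-enoate | COC(=O)/C(C/C=C(\C)CCC=C(C)C)=C/COP(=O)(OCC)OCC
A7 | alternative 3 | methyl (2R,4E)-2-ethenyl-2,5,9-trimethyldeca-4,8-dienoate | C=C[C@@](C)(C/C=C(\C)CCC=C(C)C)C(=O)OC
A8 | alternative 3 | methyl (2R,4E)-2-acetyl-2,5,9-trimethyldeca-4,8-dienoate | CC(=O)[C@@](C)(C/C=C(\C)CCC=C(C)C)C(=O)OC
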